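## The problem

The target is an isoflavone, a 3-arylchromen-4-one. Ring A is a phloroglucinol unit (5-OH, 7-OH, ring oxygen O1) that carries a 3-hydroxy-3-methylbutyl chain at C6. Ring B is a 2'-hydroxyphenyl ring with a 2,2-dimethyl-2H-pyran fused linearly through O–C4' and C5'. There is no stereocentre, so nothing has to be controlled or relayed; the only stereocentre the plan creates is a transient ketal carbon that is erased again. The difficulties are regiochemical: the chain must sit at C6 and not at the electronically similar C8, and the pyran must close onto C5' and not onto C3', which lies between two oxygens. Three groups will not survive rough treatment. The chromene olefin is sensitive to strong acid, hydrogenation and electrophilic halogen. The pyranone is opened by hydroxide and attacked at C2 by hard nucleophiles. The tertiary alcohol cyclises under acid onto O5 or O7 to a dimethylchroman, or dehydrates, so no acidic step may follow its formation. The chain also offers the opening: C1''' is a benzylic carbon flanked by the phenolic oxygens O5 and O7. A 6-hydroxymethyl phenol can therefore lose water to an ortho-quinone methide, and C1'''–C3''' with the tertiary oxygen map onto that quinone methide plus a 2-oxygenated propene.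

## Retrosynthesis

**C3'''–CH3.** Target 21 is cut at one methyl–carbinol bond to give methyl ketone 20. Hydration of a prenyl group would have to distinguish the chain olefin from the chromene olefin, and a double addition to an ester needs more forcing conditions. Ketone 20 is one carbon simpler and not acid-sensitive. The forward step asks for a methyl Grignard reagent in excess, with the three phenoxides deactivating the pyranone, and a neutral work-up.

**O7–C3''' (unmasking).** Ketone 20 is the hydrolysis product of the cyclic mixed ketal 19. This is a functional-group change only, but it exposes the cycloadduct. The forward step needs acid dilute enough to leave the chromene alone.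

**C1'''–C2''' and O7–C3''' (key cut).** Ketal 19 is divided into ortho-quinone methide 18 and 2-methoxypropene 17; 18 comes from the 6-hydroxymethyl tetraol 16 by loss of water. The neighbouring cuts are worse: alkylating ring A with a four-carbon electrophile meets the C6/C8/O ambiguity, and cross-coupling at C6 would need a halide between two ortho substituents. The quinone methide route needs only a one-carbon handle at C6, which can be placed early and unambiguously. The chain shrinks to CH2OH and the partner is a commodity enol ether. The forward reaction must be neutral and thermal, with enough 17 to outrun self-trapping.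

**Protecting groups.** Tetraol 16 is too prone to ionise to be carried far. It is unveiled in one operation from 15, which has two methoxymethyl (MOM) ethers on O7 and O2' and an isopropylidene ketal tying O5 to the benzylic oxygen.

**C3–C1'.** Isoflavone 15 is cut between the pyranone and ring B into 3-iodochromone 7 and pinacol boronate 14 (Suzuki–Miyaura coupling). A deoxybenzoin route would need acidic one-carbon insertion in the presence of the chromene and the benzylic ether. The coupling is convergent and splits the molecule into halves of similar size. It must tolerate an ortho-alkoxy boronate and use a base too mild to open the pyranone.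

**Pyranone ring of 7.** The O1–C2 and C2–C3 bonds are cut back to acetophenone 5, with C2 coming from an amide acetal via enaminone 6, and iodine entering at C3 during closure. In 5 the ketone has only one free ortho hydroxyl. The other flanking oxygen is locked in the isopropylidene ketal with the benzylic CH2O. Ring closure can therefore only place the CH2O carbon at C6, never at C8.

**The C6 carbon.** Ketal 5 comes from salicyl alcohol 4, and 4 from aldehyde 3. The aryl–CHO bond of 3 is cut to give 2, the 4-O-MOM ether of phloroacetophenone 1. Compound 2 is symmetric, so formylation at either free ring position gives the same product; the alternative, formylating a finished 5,7-dioxygenated chromone, has no such control. After reduction the benzylic hydroxyl has exactly one free phenolic neighbour, which fixes the ketal. The ring A sequence thus starts from commodity 1.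

**Ring B.** Boronate 14 comes from bromide 13, and chromene 13 from chromanone 11 by reduction to 12 and elimination. Chromanone 10 (the free phenol of 11) is cut into 4-bromoresorcinol 8 and 3-methylbut-2-enoic acid 9 (Friedel–Crafts acylation, then oxa-Michael closure). The bromine is present from the start: it leaves only one activated acylation site, which enforces the linear fusion, and it marks the later coupling carbon. Halogenating a 7-hydroxychromanone afterwards (C6 or C8) or chromenylating a resorcinol with an enal (linear or angular) would both raise regiochemical questions.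

## Roads not taken

**Alternative 1:** Four C–CH3 bonds would be cut at once, two at C3''' and two at the pyran carbon of ring B. The precursor is the ester–coumarin A1, with a methyl propanoate chain at C6 and ring B as a 7-MOM-oxycoumarin. MeLi with CeCl3 would add twice to the ester and twice to the lactone to give diol A2, which has the chain carbinol and a (Z)-allylic tertiary carbinol ortho to the freed 4'-OH; acid would then close the chromene.
- Merits: both dimethylcarbinol units come from robust carbonyl groups, the chromene olefin appears only at the end, and coumarin-to-dimethylchromene conversion by methyl organometallics is classical. Four C–C bonds in one operation is better bond economy than the chosen plan offers.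
- Weak points: A1 has a third electrophile, the pyranone, and with MOM ethers on O5 and O7 it has no phenoxide shielding. The closing acid step must dehydrate one tertiary alcohol while sparing the other, and the MOM removal in the same step frees O5 and O7 next to it, which is exactly the acid sensitivity of the target. The propanoate chain still has to be placed at C6, so the regiochemical problem remains.
- Comparison: the chosen plan forms only one C–CH3 bond late, but does so on a triphenoxide and never exposes the tertiary alcohol to acid.

**Alternative 2:** Ring B would be built by benzannulation, cutting C1'–C2', C2'–C3' and C4'–C5'. Photochemical Wolff rearrangement of the chromon-3-yl diazo enone A3 would give a vinylketene. It would add (triisopropylsilyloxy)ethyne A4 by [2+2] cycloaddition, four-electron ring opening and six-electron ring closure to give the 2'-hydroxy-4'-silyloxy isoflavone A5.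
- Merits: the resorcinol oxygens arrive already differentiated and no cross-coupling is needed.
- Weak points: A5 still lacks the pyran ring, and annulating it onto the 4'-oxygen must choose C5' over the more activated C3'. A3 needs the whole of ring A with its chain, so the C6 problem is only postponed. A3 also needs several homologation steps from a 3-formylchromone, and a chromone enone is itself photoreactive.
- Comparison: the bond this route works hardest for, C3–C1', is the one a Suzuki–Miyaura coupling makes reliably. The chosen plan also gets the linear chromene from 4-bromoresorcinol with the bromine fixing regiochemistry. Alternative 2 is longer and riskier without solving anything the chosen plan leaves open.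

**Alternative 3:** Ring A would be built by benzannulation on a pyranone, cutting C4a–C5, C5–C6 and C7–C8. Blue-light Wolff rearrangement of the 5-aryl-4-pyranon-2-yl diazomethyl ketone A6 would give a pyranonylketene. The siloxyalkyne A7 carries the complete, silyl-protected chain and would add to give the 5-hydroxy-7-silyloxy-6-alkyl isoflavone A8.
- Merits: the alkyne polarisation puts the chain carbon at C6 and the siloxy carbon at C7 in the bond-forming event itself. The tertiary alcohol arrives finished and protected, so no Grignard addition is needed on a chromone. O5 and O7 emerge differentiated. In these three respects this road is better than the chosen plan.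
- Weak points: A6 is far from commercial material; it needs a 5-aryl-4-oxopyran-2-carboxylic acid and a diazomethane homologation. A7 needs ynolate chemistry. The vinyl part of the ketene is a cross-conjugated pyranone double bond, a less secure case for this benzannulation. The 2H-chromene on ring B is photochromic and would be irradiated along with the diazo ketone.
- Comparison: the chosen plan sets against it commodity starting materials, known reaction classes at every step, C6 regiocontrol by symmetry plus a ketal tether, and no light on the chromene.

Key step: step 11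

Assumption: ketal 19 forms as a racemate (one enantiomer is drawn) and its stereocentre is destroyed in step 12; ketone 20 is drawn open-chain although it may equilibrate with its cyclic hemiketal, which reacts through the open form.

## Route

Step 1
Reactants: 1 2,4,6-trihydroxyacetophenone
Product: 2 1-[2,6-dihydroxy-4-(methoxymethoxy)phenyl]ethan-1-one
Conditions: MOMCl (1.0 equiv), i-Pr2NEt (1.1 equiv), THF, 0 °C
Reagents that add atoms: chloromethyl methyl ether, COCCl
Why: Williamson-type O-alkylation; the 4-OH para to the acetyl group is the most acidic and the only hydroxyl not held in a hydrogen bond to the ketone, so one equivalent of reagent should react there first, and the bis-ether by-product is separable.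

Step 2
Reactants: 2 1-[2,6-dihydroxy-4-(methoxymethoxy)phenyl]ethan-1-one
Product: 3 3-acetyl-2,4-dihydroxy-6-(methoxymethoxy)benzaldehyde
Conditions: (chloromethylene)dimethyliminium chloride (1.2 equiv), MeCN, 0 °C to rt; then aq. NaOAc, rt
Reagents that add atoms: (chloromethylene)dimethyliminium chloride, C[N+](C)=CCl.[Cl-]; water, O
Why: Vilsmeier–Haack formylation of a phloroglucinol ring; 2 is symmetric, so either free position gives the same aldehyde, and the first formyl group deactivates the ring against a second. The preformed salt without POCl3 and the buffered hydrolysis are chosen to spare the MOM ether, and the low temperature to spare the acetyl group.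

Step 3
Reactants: 3 3-acetyl-2,4-dihydroxy-6-(methoxymethoxy)benzaldehyde
Product: 5 1-[7-hydroxy-5-(methoxymethoxy)-2,2-dimethyl-4H-1,3-benzodioxin-8-yl]ethan-1-one, via salicyl alcohol 4 (not isolated)
Conditions: NaBH4, THF–MeOH, 0 °C; AcOH to pH 6, evaporate; then Me2C(OMe)2, PPTS, acetone, rt
Reagents that add atoms: 2,2-dimethoxypropane, COC(C)(C)OC
Why: Borohydride reduces the aldehyde much faster than the doubly chelated aryl ketone. The labile salicyl alcohol 4 is then locked by acid-catalysed isopropylidene ketal formation with its only free phenolic neighbour; the other ortho oxygen carries MOM, so the ketal regiochemistry is unambiguous.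

Step 4
Reactants: 5 1-[7-hydroxy-5-(methoxymethoxy)-2,2-dimethyl-4H-1,3-benzodioxin-8-yl]ethan-1-one
Product: 7 3-iodo-7-(methoxymethoxy)-4H-chromen-4-one bearing an isopropylidene ketal bridge between O5 and the C6 CH2O group, via enaminone 6 (not isolated)
Conditions: Me2NCH(OMe)2, toluene, 90 °C; evaporate; then I2, pyridine, CHCl3, rt
Reagents that add atoms: N,N-dimethylformamide dimethyl acetal, COC(OC)N(C)C; iodine, II
Why: Condensation of the methyl ketone with the amide acetal gives enaminone 6. Iodination at its alpha carbon triggers attack of the one free ortho phenol and loss of dimethylamine (the standard 3-iodochromone synthesis); the other flanking oxygen is tied up in the ketal, so the CH2O carbon must end at C6.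

Step 5
Reactants: 8 4-bromoresorcinol; 9 3-methylbut-2-enoic acid
Product: 10 6-bromo-7-hydroxy-2,2-dimethylchroman-4-one
Conditions: P2O5, MeSO3H, 70 °C
Reagents that add atoms: none
Why: Friedel–Crafts acylation at the only open position ortho to one hydroxyl and para to the other, followed by oxa-Michael closure of the chelated ortho hydroxyl onto the dimethyl enone. The bromine therefore ends at C6 beside the 7-OH and the fusion is linear.

Step 6
Reactants: 10 6-bromo-7-hydroxy-2,2-dimethylchroman-4-one
Product: 11 6-bromo-7-(methoxymethoxy)-2,2-dimethylchroman-4-one
Conditions: MOMCl, i-Pr2NEt, CH2Cl2, 0 °C to rt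
Reagents that add atoms: chloromethyl methyl ether, COCCl
Why: O-alkylation of the acidic phenol para to the ketone; MOM withstands the organolithium step and later assists it by chelation.

Step 7
Reactants: 11 6-bromo-7-(methoxymethoxy)-2,2-dimethylchroman-4-one
Product: 13 6-bromo-7-(methoxymethoxy)-2,2-dimethyl-2H-chromene, via chroman-4-ol 12 (not isolated)
Conditions: NaBH4, MeOH–THF, 0 °C; aqueous work-up; then MsCl, Et3N, CH2Cl2, 0 °C to rt
Reagents that add atoms: none
Why: Ketone reduction gives the racemic benzylic carbinol 12, whose stereocentre is removed at once. Its mesylate is activated by the para alkoxy group and eliminates under Et3N to the conjugated chromene (dehydration via sulfonate); the basic conditions keep the MOM ether.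

Step 8
Reactants: 13 6-bromo-7-(methoxymethoxy)-2,2-dimethyl-2H-chromene
Product: 14 2-[7-(methoxymethoxy)-2,2-dimethyl-2H-chromen-6-yl]-4,4,5,5-tetramethyl-1,3,2-dioxaborolane
Conditions: n-BuLi, THF, −78 °C; then i-PrOBpin, −78 °C to rt; aq. NH4Cl
Reagents that add atoms: 2-isopropoxy-4,4,5,5-tetramethyl-1,3,2-dioxaborolane, CC(C)OB1OC(C)(C)C(C)(C)O1
Why: Bromine–lithium exchange is faster than any deprotonation at −78 °C. The aryllithium is stabilised by the ortho MOM oxygen and is trapped by the borate ester (borylation via organolithium).

Step 9
Reactants: 7 3-iodo-7-(methoxymethoxy)-4H-chromen-4-one bearing the O5/C6-CH2O isopropylidene ketal; 14 2-[7-(methoxymethoxy)-2,2-dimethyl-2H-chromen-6-yl]-4,4,5,5-tetramethyl-1,3,2-dioxaborolane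
Product: 15 7-(methoxymethoxy)-3-[7-(methoxymethoxy)-2,2-dimethyl-2H-chromen-6-yl]-4H-chromen-4-one bearing the O5/C6-CH2O isopropylidene ketal
Conditions: Pd(dppf)Cl2 (5 mol %), K2CO3, 1,4-dioxane–H2O, 80 °C
Reagents that add atoms: none
Why: Suzuki–Miyaura coupling of a 3-iodochromone with an ortho-alkoxyaryl boronate, the standard isoflavone construction. Oxidative addition into the C3–I bond is fast, and aqueous carbonate is too weak a nucleophile to open the pyranone.

Step 10
Reactants: 15 the fully protected isoflavone
Product: 16 5,7-dihydroxy-6-(hydroxymethyl)-3-(7-hydroxy-2,2-dimethyl-2H-chromen-6-yl)-4H-chromen-4-one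
Conditions: 2 M aq. HCl, THF, 45 °C, degassed, no alcohol co-solvent
Reagents that add atoms: none
Why: Acid hydrolysis of two aryl MOM acetals and the isopropylidene ketal in one operation. With water as the only nucleophile, any benzylic cation that forms returns to the benzyl alcohol, and the chromene tolerates dilute acid.

Step 11
Reactants: 16 5,7-dihydroxy-6-(hydroxymethyl)-3-(7-hydroxy-2,2-dimethyl-2H-chromen-6-yl)-4H-chromen-4-one; 17 2-methoxypropene
Product: 19 5-hydroxy-3-(7-hydroxy-2,2-dimethyl-2H-chromen-6-yl)-8-methoxy-8-methyl-7,8-dihydro-4H,6H-pyrano[3,2-g]chromen-4-one (racemic ketal), via ortho-quinone methide 18 (not isolated)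
Conditions: 17 (40 equiv), 1,4-dioxane, sealed tube, 110 °C, acid-free glassware
Reagents that add atoms: none
Why: Thermal 1,4-dehydration of the ortho-hydroxybenzyl alcohol, with the 7-OH passing its proton to the benzylic hydroxyl, gives ortho-quinone methide 18, an electron-poor 1-oxadiene whose exocyclic CH2 is the electrophilic end. The electron-rich enol ether 17 adds in an inverse-electron-demand hetero-Diels–Alder reaction: its nucleophilic CH2 bonds to the quinone methide CH2 (C1'''–C2''') and its oxygenated carbon to O7 (O7–C3'''), driven by rearomatisation of ring A. The closest known reaction type is the trapping of thermally generated ortho-quinone methides by vinyl ethers to give 2-alkoxychromans, a class also known for quinone methides derived from 7-hydroxyisoflavones. The one new ring is a six-membered cyclic ketal closed by [4+2] cycloaddition, concerted but asynchronous and equivalent to conjugate addition followed by six-membered capture of the oxocarbenium ion by the ring oxygen. The ketal carbon is the only new stereocentre; nothing in the achiral substrate biases it, so 19 forms as a racemate, which does not matter because step 12 destroys it. The regiochemistry of the cycloaddition is fixed by the polarisation of both partners; O7 is expected to serve as the heteroatom in preference to the chelated O5, and the O5 isomer would hydrolyse to the same ketone. Chemoselectivity rests on the large excess of 17, which should beat the phenolic ring positions and the chromene olefin of a second molecule as traps, and on the absence of acid, which keeps 17 from forming mixed ketals with the phenols.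

Step 12
Reactants: 19 the racemic 2-methoxy-2-methylchroman ketal
Product: 20 5,7-dihydroxy-3-(7-hydroxy-2,2-dimethyl-2H-chromen-6-yl)-6-(3-oxobutyl)-4H-chromen-4-one
Conditions: 0.5 M aq. HCl, THF, rt
Reagents that add atoms: water, O
Why: Acid-catalysed hydrolysis of a mixed aryl methyl ketal: loss of methanol gives an oxocarbenium ion, water adds, and the hemiketal opens to the phenol and the methyl ketone. This is far milder than anything that would harm the chromene, and an O5-linked ketal or stray isopropenyl-derived phenol ketals would converge on 20.

Step 13
Reactants: 20 5,7-dihydroxy-3-(7-hydroxy-2,2-dimethyl-2H-chromen-6-yl)-6-(3-oxobutyl)-4H-chromen-4-one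
Product: 21 5,7-dihydroxy-6-(3-hydroxy-3-methylbutyl)-3-(7-hydroxy-2,2-dimethyl-2H-chromen-6-yl)-4H-chromen-4-one (target)
Conditions: MeMgBr (8 equiv), THF, 0 °C to rt; then sat. aq. NH4Cl
Reagents that add atoms: methylmagnesium bromide, C[Mg]Br
Why: Grignard 1,2-addition; the first three equivalents form the magnesium phenoxides, which turn the chromone into an unreactive vinylogous carboxylate, so the remaining reagent should add only to the dialkyl ketone. The neutral NH4Cl work-up avoids acid-induced cyclisation of the new tertiary alcohol onto O5 or O7.

## Compound list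

1 | 2,4,6-trihydroxyacetophenone | CC(=O)c1c(O)cc(O)cc1O | starting material
2 | 1-[2,6-dihydroxy-4-(methoxymethoxy)phenyl]ethan-1-one | CC(=O)c1c(O)cc(OCOC)cc1O | intermediate
3 | 3-acetyl-2,4-dihydroxy-6-(methoxymethoxy)benzaldehyde | CC(=O)c1c(O)cc(OCOC)c(C=O)c1O | intermediate
4 | 1-[2,6-dihydroxy-3-(hydroxymethyl)-4-(methoxymethoxy)phenyl]ethan-1-one (salicyl alcohol, not isolated) | CC(=O)c1c(O)cc(OCOC)c(CO)c1O | intermediate
5 | 1-[7-hydroxy-5-(methoxymethoxy)-2,2-dimethyl-4H-1,3-benzodioxin-8-yl]ethan-1-one | CC(=O)c1c(O)cc(OCOC)c2COC(C)(C)Oc12 | intermediate
6 | (E)-3-(dimethylamino)-1-[7-hydroxy-5-(methoxymethoxy)-2,2-dimethyl-4H-1,3-benzodioxin-8-yl]prop-2-en-1-one (enaminone, not isolated) | CN(C)/C=C/C(=O)c1c(O)cc(OCOC)c2COC(C)(C)Oc12 | intermediate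
7 | 3-iodo-7-(methoxymethoxy)-4H-chromen-4-one with O5 and the C6 CH2O group joined as an isopropylidene ketal (2,2-dimethyl-4H-1,3-dioxin fused at C5–C6) | O=c1c(I)coc2cc(OCOC)c3COC(C)(C)Oc3c12 | intermediate
8 | 4-bromoresorcinol (4-bromobenzene-1,3-diol) | Oc1ccc(Br)c(O)c1 | starting material
9 | 3-methylbut-2-enoic acid | CC(C)=CC(=O)O | starting material
10 | 6-bromo-7-hydroxy-2,2-dimethylchroman-4-one | CC1(C)CC(=O)c2cc(Br)c(O)cc2O1 | intermediate
11 | 6-bromo-7-(methoxymethoxy)-2,2-dimethylchroman-4-one | CC1(C)CC(=O)c2cc(Br)c(OCOC)cc2O1 | intermediate
12 | 6-bromo-7-(methoxymethoxy)-2,2-dimethylchroman-4-ol (racemic, not isolated) | CC1(C)CC(O)c2cc(Br)c(OCOC)cc2O1 | intermediate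
13 | 6-bromo-7-(methoxymethoxy)-2,2-dimethyl-2H-chromene | CC1(C)C=Cc2cc(Br)c(OCOC)cc2O1 | intermediate
14 | 2-[7-(methoxymethoxy)-2,2-dimethyl-2H-chromen-6-yl]-4,4,5,5-tetramethyl-1,3,2-dioxaborolane | CC1(C)C=Cc2cc(B3OC(C)(C)C(C)(C)O3)c(OCOC)cc2O1 | intermediate
15 | 7-(methoxymethoxy)-3-[7-(methoxymethoxy)-2,2-dimethyl-2H-chromen-6-yl]-4H-chromen-4-one with the O5/C6-CH2O isopropylidene ketal | O=c1c(-c2cc3C=CC(C)(C)Oc3cc2OCOC)coc2cc(OCOC)c3COC(C)(C)Oc3c12 | intermediate
16 | 5,7-dihydroxy-6-(hydroxymethyl)-3-(7-hydroxy-2,2-dimethyl-2H-chromen-6-yl)-4H-chromen-4-one | OCc1c(O)cc2occ(-c3cc4c(cc3O)OC(C)(C)C=C4)c(=O)c2c1O | intermediate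
17 | 2-methoxypropene | COC(C)=C | starting material
18 | 5-hydroxy-3-(7-hydroxy-2,2-dimethyl-2H-chromen-6-yl)-6-methylidene-chromene-4,7(6H)-dione (ortho-quinone methide, not isolated) | C=C1C(=O)C=C2OC=C(c3cc4C=CC(C)(C)Oc4cc3O)C(=O)C2=C1O | intermediate
19 | 5-hydroxy-3-(7-hydroxy-2,2-dimethyl-2H-chromen-6-yl)-8-methoxy-8-methyl-7,8-dihydro-4H,6H-pyrano[3,2-g]chromen-4-one (racemic; one enantiomer drawn) | CO[C@@]1(C)CCc2c(O1)cc1occ(-c3cc4c(cc3O)OC(C)(C)C=C4)c(=O)c1c2O | intermediate
20 | 5,7-dihydroxy-3-(7-hydroxy-2,2-dimethyl-2H-chromen-6-yl)-6-(3-oxobutyl)-4H-chromen-4-one | CC(=O)CCc1c(O)cc2occ(-c3cc4c(cc3O)OC(C)(C)C=C4)c(=O)c2c1O | intermediate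
21 | 5,7-dihydroxy-6-(3-hydroxy-3-methylbutyl)-3-(7-hydroxy-2,2-dimethyl-2H-chromen-6-yl)-4H-chromen-4-one (CNP0113306.0) | CC(C)(O)CCc1c(O)cc2occ(-c3cc4c(cc3O)OC(C)(C)C=C4)c(=O)c2c1O | target

## Step count and points of risk

Total: 13 steps. Longest linear sequence: 9 steps (steps 1–4 and 9–13; the ring B branch, steps 5–8 and 9–13, is equally long).

**Step 11 (key step).** The quinone methide may form too slowly at a temperature the tetraol tolerates. Once formed, it may be consumed by a second substrate molecule, through alkylation of its phenolic ring positions or addition to its chromene olefin, before the volatile enol ether reaches it. The acidic 7-OH may also catalyse ketal exchange of 17 with the hydroxyl groups. The fallback sets out from 16 and replaces the cycloaddition by a conjugate addition of a carbon acid. Heating 16 in pentane-2,4-dione as co-solvent should give the adduct 3-{[5,7-dihydroxy-3-(7-hydroxy-2,2-dimethyl-2H-chromen-6-yl)-4-oxo-4H-chromen-6-yl]methyl}pentane-2,4-dione F1. Retro-Claisen deacetylation with K2CO3 in ethanol, the classical alkylation–cleavage route to 4-arylbutan-2-ones, then gives ketone 20, where the route is rejoined.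

**Step 10.** Under the acid needed to cleave aryl MOM ethers, the freed benzylic alcohol can ionise and alkylate a second molecule, and the liberated formaldehyde can be captured by the electron-rich rings. The fallback sets out from 15 and moves the strong acid to a stage with no benzylic alcohol. Aqueous acetic acid in THF at 40 °C should remove only the isopropylidene ketal and give 5-hydroxy-6-(hydroxymethyl)-7-(methoxymethoxy)-3-[7-(methoxymethoxy)-2,2-dimethyl-2H-chromen-6-yl]-4H-chromen-4-one F2. Heating F2 with 17 as in step 11, now through O5, should give the angular 2-methoxy-2-methylpyrano ketal F3, fused at C5–C6 and still carrying both MOM ethers. HCl in methanol at 50 °C then cleaves the ketal and both MOM ethers to give 20.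

**Step 2.** The MOM ether may be lost to the hydrogen chloride released during substitution, and the iminium salt may attack the enolisable acetyl group on the way to a 3-formylchromone. The fallback sets out from 2 and installs the carbon directly at the alcohol oxidation level. Phenylboronic acid, paraformaldehyde and catalytic propanoic acid in refluxing toluene with water removal (boronic-acid-templated ortho-hydroxymethylation) should give 1-[7-hydroxy-5-(methoxymethoxy)-2-phenyl-4H-1,3,2-benzodioxaborin-8-yl]ethan-1-one F4. Exchange with propane-1,3-diol releases salicyl alcohol 4, which enters the second half of step 3.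

**Step 13.** The magnesium triphenoxide may precipitate and leave the addition incomplete, the methyl ketone may be enolised, or the reagent may attack C2 of the pyranone. The fallback sets out from 20. TBSCl and imidazole should silylate O7 and O2', leaving the chelated 5-OH, to give the bis-silyl ketone 7-(tert-butyldimethylsilyloxy)-3-[7-(tert-butyldimethylsilyloxy)-2,2-dimethyl-2H-chromen-6-yl]-5-hydroxy-6-(3-oxobutyl)-4H-chromen-4-one F5. MeMgBr with anhydrous CeCl3 at −78 °C adds to the ketone of this soluble substrate to give the bis-silyl tertiary alcohol F6, and Bu4NF buffered with acetic acid removes the silyl groups without acid to give 21.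

**Step 9.** The hindered, electron-rich boronate may protodeboronate, and the pyranone may be opened by aqueous base at 80 °C. The fallback sets out from 13 and avoids both boron and base. Bromine–lithium exchange followed by ZnCl2 gives [7-(methoxymethoxy)-2,2-dimethyl-2H-chromen-6-yl]zinc chloride F7, which is coupled with 7 under Pd(PPh3)4 in THF at 50 °C (Negishi coupling) to give 15.

## Further compounds

F1 | step 11 | 3-{[5,7-dihydroxy-3-(7-hydroxy-2,2-dimethyl-2H-chromen-6-yl)-4-oxo-4H-chromen-6-yl]methyl}pentane-2,4-dione | CC(=O)C(Cc1c(O)cc2occ(-c3cc4C=CC(C)(C)Oc4cc3O)c(=O)c2c1O)C(C)=O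
F2 | step 10 | 5-hydroxy-6-(hydroxymethyl)-7-(methoxymethoxy)-3-[7-(methoxymethoxy)-2,2-dimethyl-2H-chromen-6-yl]-4H-chromen-4-one | OCc1c(OCOC)cc2occ(-c3cc4C=CC(C)(C)Oc4cc3OCOC)c(=O)c2c1O
F3 | step 10 | angular 2-methoxy-2-methyl-3,4-dihydro-2H-pyrano ketal fused through O5 and C6, with 7-O-MOM and 2'-O-MOM (racemic) | COC1(C)CCc2c(OCOC)cc3occ(-c4cc5C=CC(C)(C)Oc5cc4OCOC)c(=O)c3c2O1
F4 | step 2 | 1-[7-hydroxy-5-(methoxymethoxy)-2-phenyl-4H-1,3,2-benzodioxaborin-8-yl]ethan-1-one | CC(=O)c1c(O)cc(OCOC)c2COB(c3ccccc3)Oc12
F5 | step 13 | 7-(tert-butyldimethylsilyloxy)-3-[7-(tert-butyldimethylsilyloxy)-2,2-dimethyl-2H-chromen-6-yl]-5-hydroxy-6-(3-oxobutyl)-4H-chromen-4-one | CC(=O)CCc1c(O[Si](C)(C)C(C)(C)C)cc2occ(-c3cc4C=CC(C)(C)Oc4cc3O[Si](C)(C)C(C)(C)C)c(=O)c2c1O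
F6 | step 13 | 7-(tert-butyldimethylsilyloxy)-3-[7-(tert-butyldimethylsilyloxy)-2,2-dimethyl-2H-chromen-6-yl]-5-hydroxy-6-(3-hydroxy-3-methylbutyl)-4H-chromen-4-one | CC(C)(O)CCc1c(O[Si](C)(C)C(C)(C)C)cc2occ(-c3cc4C=CC(C)(C)Oc4cc3O[Si](C)(C)C(C)(C)C)c(=O)c2c1O
F7 | step 9 | [7-(methoxymethoxy)-2,2-dimethyl-2H-chromen-6-yl]zinc chloride | Cl[Zn]c1cc2C=CC(C)(C)Oc2cc1OCOC
A1 | alternative 1 | methyl 3-{5,7-bis(methoxymethoxy)-3-[7-(methoxymethoxy)-2-oxo-2H-chromen-6-yl]-4-oxo-4H-chromen-6-yl}propanoate | COC(=O)CCc1c(OCOC)cc2occ(-c3cc4ccc(=O)oc4cc3OCOC)c(=O)c2c1OCOC
A2 | alternative 1 | tetramethylated diol with a (Z)-3-hydroxy-3-methylbut-1-enyl group at C5' and free 4'-OH | CC(C)(O)CCc1c(OCOC)cc2occ(-c3cc(/C=C\C(C)(C)O)c(O)cc3OCOC)c(=O)c2c1OCOC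
A3 | alternative 2 | (E)-1-diazo-4-[5,7-bis(methoxymethoxy)-6-(3-methyl-3-triethylsilyloxybutyl)-4-oxo-4H-chromen-3-yl]but-3-en-2-one | [N-]=[N+]=CC(=O)/C=C/c1coc2cc(OCOC)c(CCC(C)(C)O[Si](CC)(CC)CC)c(OCOC)c2c1=O
A4 | alternative 2 | (triisopropylsilyloxy)ethyne | C#CO[Si](C(C)C)(C(C)C)C(C)C
A5 | alternative 2 | 2'-hydroxy-4'-(triisopropylsilyloxy) isoflavone with 5,7-bis-MOM ring A and the triethylsilyl-protected chain | CC(C)(O[Si](CC)(CC)CC)CCc1c(OCOC)cc2occ(-c3ccc(O[Si](C(C)C)(C(C)C)C(C)C)cc3O)c(=O)c2c1OCOC
A6 | alternative 3 | 2-diazo-1-{5-[7-(methoxymethoxy)-2,2-dimethyl-2H-chromen-6-yl]-4-oxo-4H-pyran-2-yl}ethan-1-one | [N-]=[N+]=CC(=O)c1cc(=O)c(-c2cc3C=CC(C)(C)Oc3cc2OCOC)co1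
A7 | alternative 3 | triethyl{[2-methyl-6-(triisopropylsilyloxy)hex-5-yn-2-yl]oxy}silane | CC(C)(O[Si](CC)(CC)CC)CCC#CO[Si](C(C)C)(C(C)C)C(C)C
A8 | alternative 3 | 5-hydroxy-7-(triisopropylsilyloxy)-6-(3-methyl-3-triethylsilyloxybutyl) isoflavone with the 2'-O-MOM chromene ring B | CC(C)(O[Si](CC)(CC)CC)CCc1c(O[Si](C(C)C)(C(C)C)C(C)C)cc2occ(-c3cc4c(cc3OCOC)OC(C)(C)C=C4)c(=O)c2c1O
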